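**Retrosynthetic overview**

1. Target 24 ⇐ tetra-O-benzyl isoflavone 23 by hydrogenolysis of the four benzyl ethers.
2. 23 ⇐ acrylic acid 21 by cutting C4–C4a. In ring A, C8a (O1), C8, C7, C6 and C5 all carry oxygen and C4a is the only carbon left, so an acyl carbon C4 tethered through O1–C2=C3 can only bond there. The pyranone is the only ring formed; both benzene rings are bought.
3. 21 ⇐ phenol 11 + (Z)-enol tosylate 19: the O1–C2 bond is made by addition–elimination, which fixes which oxygen becomes O1.
4. 11 ⇐ 2-methoxyresorcinol 1 by two formylation/Baeyer–Villiger oxygenations, the second placed ortho to the free phenol. 19 ⇐ aldehyde 12 by one-carbon homologation (14 supplies C4) and C-formylation (17 supplies C2).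

Key step: step 14

**Remarks on the chemistry**

- The target has no stereocentre and no stereogenic double bond, so no configuration has to be set.
- Assumption: acrylates 18–22 are drawn as Z isomers (carbonyl cis to the oxygen on C3). Any E isomer is carried on, because the two interconvert under the acidic conditions of step 14.
- Compound 15 is expected as an alkene-isomer mixture, racemic at sulfur, and is drawn without descriptors; both elements are erased in step 9.

**Route**

Step 1
Reactants: 1 2-methoxyresorcinol
Product: 3 2,4-dihydroxy-3-methoxybenzaldehyde, via aryl iminium chloride 2 (not isolated)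
Conditions: POCl3, DMF, MeCN, 0 °C → rt; then H2O, 50 °C
Reagents that add atoms: N,N-dimethylformamide CN(C)C=O; water O
Why: Vilsmeier–Haack formylation; C4 and C6 of 1 are equivalent and each is ortho to one hydroxyl and para to the other, C5 is meta to both, and the iminium group of 2 deactivates the ring against a second substitution.

Step 2
Reactants: 3 2,4-dihydroxy-3-methoxybenzaldehyde
Product: 4 2,4-bis(benzyloxy)-3-methoxybenzaldehyde
Conditions: BnBr, K2CO3, DMF, 60 °C
Reagents that add atoms: benzyl bromide BrCc1ccccc1
Why: Williamson etherification of both phenoxides; the hydrogen-bonded 2-hydroxyl needs warming but there is no competing site.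

Step 3
Reactants: 4 2,4-bis(benzyloxy)-3-methoxybenzaldehyde
Product: 6 2,4-bis(benzyloxy)-3-methoxyphenol, via aryl formate 5 (not isolated)
Conditions: mCPBA, CH2Cl2, 0 °C → rt; then MeOH, K2CO3 (cat.), rt
Reagents that add atoms: 3-chloroperbenzoic acid OOC(=O)c1cccc(Cl)c1
Why: Baeyer–Villiger oxidation in the Dakin sense; with alkoxy groups ortho and para to the formyl group the aryl group migrates in the Criegee intermediate, and the formate is then cleaved by transesterification.

Step 4
Reactants: 6 2,4-bis(benzyloxy)-3-methoxyphenol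
Product: 8 3,5-bis(benzyloxy)-2-hydroxy-4-methoxybenzaldehyde, via hydroxymethylphenol 7 (not isolated)
Conditions: MgCl2, Et3N, (CH2O)n, MeCN, reflux
Reagents that add atoms: formaldehyde (as paraformaldehyde) C=O
Why: Magnesium-mediated ortho-formylation of a phenol (Casnati–Skattebøl); the magnesium phenoxide delivers formaldehyde to its only free ortho carbon within a chelate and a second formaldehyde oxidises the benzylic alkoxide by hydride transfer, so the other ring C–H, which is not ortho to the phenoxide, is left alone.

Step 5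
Reactants: 8 3,5-bis(benzyloxy)-2-hydroxy-4-methoxybenzaldehyde
Product: 9 2,3,5-tris(benzyloxy)-4-methoxybenzaldehyde
Conditions: BnBr, K2CO3, DMF, 60 °C
Reagents that add atoms: benzyl bromide BrCc1ccccc1
Why: Williamson etherification of the single, chelated phenol.

Step 6
Reactants: 9 2,3,5-tris(benzyloxy)-4-methoxybenzaldehyde
Product: 11 2,3,5-tris(benzyloxy)-4-methoxyphenol, via aryl formate 10 (not isolated)
Conditions: mCPBA, CH2Cl2, 0 °C → rt; then MeOH, K2CO3 (cat.), rt
Reagents that add atoms: 3-chloroperbenzoic acid OOC(=O)c1cccc(Cl)c1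
Why: Baeyer–Villiger oxidation with aryl migration favoured by the ortho benzyloxy and para methoxy groups; the hydroxyl set free is the future O1 and sits next to the only unsubstituted ring carbon.

Step 7
Reactants: 12 3-hydroxy-4,5-dimethoxybenzaldehyde
Product: 13 3-(benzyloxy)-4,5-dimethoxybenzaldehyde
Conditions: BnBr, K2CO3, DMF, 50 °C
Reagents that add atoms: benzyl bromide BrCc1ccccc1
Why: Williamson etherification of the only phenol.

Step 8
Reactants: 13 3-(benzyloxy)-4,5-dimethoxybenzaldehyde; 14 methyl (methylsulfinyl)methyl sulfide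
Product: 15 1-(benzyloxy)-2,3-dimethoxy-5-[2-(methylsulfinyl)-2-(methylsulfanyl)ethenyl]benzene
Conditions: Triton B (cat.), THF, reflux
Reagents that add atoms: none
Why: Knoevenagel-type condensation of the carbanion of 14, stabilised by both sulfur groups, with the aldehyde and dehydration (first stage of the Ogura–Tsuchihashi homologation).

Step 9
Reactants: 15 ketene dithioacetal S-oxide
Product: 16 methyl 2-[3-(benzyloxy)-4,5-dimethoxyphenyl]acetate
Conditions: HCl, MeOH, 0 °C → rt
Reagents that add atoms: methanol CO
Why: Acid methanolysis of a ketene dithioacetal S-oxide; C-protonation gives a sulfur-stabilised cation that takes up methanol and loses both sulfur groups as dimethyl disulfide, and the aryl benzyl ether is inert to methanolic HCl at room temperature.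

Step 10
Reactants: 16 methyl 2-[3-(benzyloxy)-4,5-dimethoxyphenyl]acetate; 17 methyl formate
Product: 18 methyl (Z)-2-[3-(benzyloxy)-4,5-dimethoxyphenyl]-3-hydroxyacrylate (enol form of the α-formyl ester)
Conditions: NaH, THF, 0 °C → rt; then aq. HCl
Reagents that add atoms: none
Why: Crossed Claisen condensation with a non-enolisable formate, driven by formation of the sodium enolate of the product.

Step 11
Reactants: 18 methyl (Z)-2-aryl-3-hydroxyacrylate
Product: 19 methyl (Z)-2-[3-(benzyloxy)-4,5-dimethoxyphenyl]-3-(tosyloxy)acrylate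
Conditions: TsCl, TMEDA, LiCl, MeCN, 0 °C
Reagents that add atoms: 4-toluenesulfonyl chloride Cc1ccc(cc1)S(Cl)(=O)=O
Why: O-Sulfonylation of the lithium-chelated enolate, in which the enolate oxygen is held cis to the ester carbonyl, so the tosylate should form with Z geometry.

Step 12
Reactants: 11 2,3,5-tris(benzyloxy)-4-methoxyphenol; 19 methyl (Z)-2-aryl-3-(tosyloxy)acrylate
Product: 20 methyl (Z)-2-[3-(benzyloxy)-4,5-dimethoxyphenyl]-3-[2,3,5-tris(benzyloxy)-4-methoxyphenoxy]acrylate
Conditions: Cs2CO3, MeCN, rt, Ar
Reagents that add atoms: none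
Why: Nucleophilic vinylic substitution by addition–elimination; the phenoxide adds to C3 of the β-sulfonyloxy acrylate and the short-lived ester enolate expels tosylate after minimal rotation, so retention of the Z geometry is expected.

Step 13
Reactants: 20 methyl (Z)-2-aryl-3-aryloxyacrylate
Product: 21 (Z)-2-[3-(benzyloxy)-4,5-dimethoxyphenyl]-3-[2,3,5-tris(benzyloxy)-4-methoxyphenoxy]acrylic acid
Conditions: LiOH, THF/MeOH/H2O, rt; then aq. HCl to pH 3
Reagents that add atoms: lithium hydroxide [Li+].[OH-]
Why: Saponification of the methyl ester (BAc2); the ester carbonyl should be attacked in preference to the donor-substituted C3, as in the hydrolysis of simple 3-aryloxyacrylates.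

Step 14
Reactants: 21 (Z)-2-aryl-3-aryloxyacrylic acid
Product: 23 5,7,8-tris(benzyloxy)-3-[3-(benzyloxy)-4,5-dimethoxyphenyl]-6-methoxy-4H-chromen-4-one, via mixed trifluoroacetic anhydride 22 (not isolated)
Conditions: (CF3CO)2O, CH2Cl2, 0 °C → rt
Reagents that add atoms: none
Why: Trifluoroacetic anhydride converts the acid into mixed anhydride 22, whose carbonyl lies cis to the aryloxy group and ionises to an acylium stabilised as a ketene–oxocarbenium by the enol ether oxygen; this attacks the one C–H position of the pentaoxygenated ring (ortho to O1 and to the C5 benzyloxy group, para to the C7 benzyloxy group), and loss of the proton from the Wheland intermediate gives the C4–C4a bond. The closest known reaction type is the Friedel–Crafts cycloacylation of 3-aryloxyacrylic acids to chromones, run here under the anhydride conditions used for acylating polyalkoxyarenes. The pyranone closes in a 6-exo mode by intramolecular electrophilic aromatic substitution. No stereocentre is formed. Regioselectivity needs no control because C4a is the only unsubstituted carbon of that ring and O1 was fixed in step 12; any E isomer should equilibrate with Z through C2 protonation or through the acylium, in which C2–C3 has single-bond character. The four benzyl ethers should survive because no mineral acid or metal Lewis acid is present and trifluoroacetic acid is the only acid formed.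

Step 15
Reactants: 23 tetra-O-benzyl isoflavone
Product: 24 5,7,8-trihydroxy-3-(3-hydroxy-4,5-dimethoxyphenyl)-6-methoxy-4H-chromen-4-one (5,7,8,3'-tetrahydroxy-6,4',5'-trimethoxyisoflavone)
Conditions: H2 (1 atm), Pd/C, EtOAc/MeOH, rt; filtration and concentration under Ar
Reagents that add atoms: none
Why: Heterogeneous hydrogenolysis of the four benzylic C–O bonds; the methyl ethers and the chromone C2=C3 bond should remain if the reaction is stopped at the calculated hydrogen uptake, and the air-sensitive polyphenol is kept under argon.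

**Compound list**

1 | 2-methoxyresorcinol | COc1c(O)cccc1O | starting material
2 | N-(2,4-dihydroxy-3-methoxybenzylidene)-N-methylmethanaminium chloride | C[N+](C)=Cc1ccc(O)c(OC)c1O.[Cl-] | intermediate
3 | 2,4-dihydroxy-3-methoxybenzaldehyde | COc1c(O)ccc(C=O)c1O | intermediate
4 | 2,4-bis(benzyloxy)-3-methoxybenzaldehyde | COc1c(OCc2ccccc2)ccc(C=O)c1OCc1ccccc1 | intermediate
5 | 2,4-bis(benzyloxy)-3-methoxyphenyl formate | COc1c(OCc2ccccc2)ccc(OC=O)c1OCc1ccccc1 | intermediate
6 | 2,4-bis(benzyloxy)-3-methoxyphenol | COc1c(OCc2ccccc2)ccc(O)c1OCc1ccccc1 | intermediate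
7 | 2,4-bis(benzyloxy)-6-(hydroxymethyl)-3-methoxyphenol (as its magnesium salt) | COc1c(OCc2ccccc2)cc(CO)c(O)c1OCc1ccccc1 | intermediate
8 | 3,5-bis(benzyloxy)-2-hydroxy-4-methoxybenzaldehyde | COc1c(OCc2ccccc2)cc(C=O)c(O)c1OCc1ccccc1 | intermediate
9 | 2,3,5-tris(benzyloxy)-4-methoxybenzaldehyde | COc1c(OCc2ccccc2)cc(C=O)c(OCc2ccccc2)c1OCc1ccccc1 | intermediate
10 | 2,3,5-tris(benzyloxy)-4-methoxyphenyl formate | COc1c(OCc2ccccc2)cc(OC=O)c(OCc2ccccc2)c1OCc1ccccc1 | intermediate
11 | 2,3,5-tris(benzyloxy)-4-methoxyphenol | COc1c(OCc2ccccc2)cc(O)c(OCc2ccccc2)c1OCc1ccccc1 | intermediate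
12 | 3-hydroxy-4,5-dimethoxybenzaldehyde | COc1cc(C=O)cc(O)c1OC | starting material
13 | 3-(benzyloxy)-4,5-dimethoxybenzaldehyde | COc1cc(C=O)cc(OCc2ccccc2)c1OC | intermediate
14 | methyl (methylsulfinyl)methyl sulfide (racemic) | CSCS(C)=O | starting material
15 | 1-(benzyloxy)-2,3-dimethoxy-5-[2-(methylsulfinyl)-2-(methylsulfanyl)ethenyl]benzene (isomer mixture, racemic at S) | COc1cc(C=C(SC)S(C)=O)cc(OCc2ccccc2)c1OC | intermediate
16 | methyl 2-[3-(benzyloxy)-4,5-dimethoxyphenyl]acetate | COC(=O)Cc1cc(OC)c(OC)c(OCc2ccccc2)c1 | intermediate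
17 | methyl formate | COC=O | starting material
18 | methyl (Z)-2-[3-(benzyloxy)-4,5-dimethoxyphenyl]-3-hydroxyacrylate | COC(=O)/C(=C\O)c1cc(OC)c(OC)c(OCc2ccccc2)c1 | intermediate
19 | methyl (Z)-2-[3-(benzyloxy)-4,5-dimethoxyphenyl]-3-(tosyloxy)acrylate | COC(=O)/C(=C\OS(=O)(=O)c1ccc(C)cc1)c1cc(OC)c(OC)c(OCc2ccccc2)c1 | intermediate
20 | methyl (Z)-2-[3-(benzyloxy)-4,5-dimethoxyphenyl]-3-[2,3,5-tris(benzyloxy)-4-methoxyphenoxy]acrylate | COC(=O)/C(=C\Oc1cc(OCc2ccccc2)c(OC)c(OCc2ccccc2)c1OCc1ccccc1)c1cc(OCc2ccccc2)c(OC)c(OC)c1 | intermediate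
21 | (Z)-2-[3-(benzyloxy)-4,5-dimethoxyphenyl]-3-[2,3,5-tris(benzyloxy)-4-methoxyphenoxy]acrylic acid | O=C(O)/C(=C\Oc1cc(OCc2ccccc2)c(OC)c(OCc2ccccc2)c1OCc1ccccc1)c1cc(OCc2ccccc2)c(OC)c(OC)c1 | intermediate
22 | mixed anhydride of 21 with trifluoroacetic acid | O=C(OC(=O)C(F)(F)F)/C(=C\Oc1cc(OCc2ccccc2)c(OC)c(OCc2ccccc2)c1OCc1ccccc1)c1cc(OCc2ccccc2)c(OC)c(OC)c1 | intermediate
23 | 5,7,8-tris(benzyloxy)-3-[3-(benzyloxy)-4,5-dimethoxyphenyl]-6-methoxy-4H-chromen-4-one | COc1cc(-c2coc3c(OCc4ccccc4)c(OCc4ccccc4)c(OC)c(OCc4ccccc4)c3c2=O)cc(OCc2ccccc2)c1OC | intermediate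
24 | 5,7,8,3'-tetrahydroxy-6,4',5'-trimethoxyisoflavone | COc1cc(-c2coc3c(O)c(O)c(OC)c(O)c3c2=O)cc(O)c1OC | target

**Step count**

Total: 15 steps. Longest linear sequence: 10 steps (steps 1–6 and 12–15, from 1). The B-ring branch (steps 7–11) has 5 steps.

**Steps most likely to fail**

1. Step 14. Trifluoroacetic acid may cause loss or migration of benzyl groups, excess anhydride may trifluoroacetylate the free ring carbon before the ring closes, or an E-configured anhydride may equilibrate too slowly. The fallback sets out from phenol 11 and makes the same C4–C4a bond with reversed polarity, without acid. Bromination with NBS (CH2Cl2, −78 → 0 °C) at the only free ring carbon should give 2,3,5-tris(benzyloxy)-6-bromo-4-methoxyphenol F1. Vinylation with 19 as in step 12 should give methyl (Z)-2-[3-(benzyloxy)-4,5-dimethoxyphenyl]-3-[2,3,5-tris(benzyloxy)-6-bromo-4-methoxyphenoxy]acrylate F2. Bromine–lithium exchange (n-BuLi, THF, −100 °C) then lets the aryllithium add to the cis ester carbonyl and expel methoxide (Parham cycloacylation), which comes back to the route at 23.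

2. Step 12. The phenoxide may attack sulfur instead of C3 (sulfonyl transfer back to the enolate), it may be oxidised by air, or the geometry may erode through reversible addition. The fallback sets out from 18 and removes the sulfur centre. Deoxychlorination with oxalyl chloride and DMF (CH2Cl2, 0 °C → rt) should give methyl (Z)-2-[3-(benzyloxy)-4,5-dimethoxyphenyl]-3-chloroacrylate F3, probably with some E isomer. Displacement of chloride by the phenoxide of 11 (K2CO3, DMF, rt) comes back to the route at 20.

3. Step 13. Hydroxide may add to C3 and expel the aryloxide (retro-vinylation), or saponification of the hindered α-aryl ester may stall. The fallback sets out from 20 and cleaves the O–CH3 bond instead of the acyl–oxygen bond: LiI in EtOAc at reflux (SN2 at the methyl group), then acidification, comes back to the route at 21. No compound outside the list is made (F0).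

**Further compounds**

F1 | step 14 | 2,3,5-tris(benzyloxy)-6-bromo-4-methoxyphenol | COc1c(OCc2ccccc2)c(Br)c(O)c(OCc2ccccc2)c1OCc1ccccc1
F2 | step 14 | methyl (Z)-2-[3-(benzyloxy)-4,5-dimethoxyphenyl]-3-[2,3,5-tris(benzyloxy)-6-bromo-4-methoxyphenoxy]acrylate | COC(=O)/C(=C\Oc1c(Br)c(OCc2ccccc2)c(OC)c(OCc2ccccc2)c1OCc1ccccc1)c1cc(OCc2ccccc2)c(OC)c(OC)c1
F3 | step 12 | methyl (Z)-2-[3-(benzyloxy)-4,5-dimethoxyphenyl]-3-chloroacrylate | COC(=O)/C(=C\Cl)c1cc(OC)c(OC)c(OCc2ccccc2)c1
F0 | step 13 | none | none
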